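**Assumption:** Pestalone G has no stereocentre and no configurationally stable axis, so the target is one achiral compound and no stereocontrol is needed. Labels: ring A = halogenated ring; ring B = formyl/prenyl ring with C1' (ketone), C2' (CHO), C3' (OH), C4' (H), C5' (OH), C6' (prenyl).

## Retrosynthetic overview

1. Pestalone G 18 ⇐ protected N-tert-octyl ketimine 17 by one global acid hydrolysis (imine, acetal, three MOM ethers, one C–Si bond).
2. 17 ⇐ one-pot union at the carbonyl C–C1' bond: ring A aryllithium + isocyanide gives a lithium aldimine (masked aroyl anion), which adds to a ring B aryne (C1'≡C6'); the new aryllithium is trapped with prenyl bromide.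
3. Ring A partner 4 ⇐ 3-methoxy-5-methylphenol 1 (ortho-bromination, para-chlorination, MOM ether).
4. Ring B aryne precursor 9 ⇐ 5-chloro-2,4-dihydroxybenzaldehyde 5 (MOM ethers, acetal, SiMe3 block at C4').
5. No ring is built: both benzene rings are bought, ring A is elaborated first, ring B second, and they are joined in step 7.

## Route

Step 1
Reactants: 1 3-methoxy-5-methylphenol
Product: 2 2-bromo-5-methoxy-3-methylphenol
Conditions: NBS (1.0 equiv, slow addition), iPr2NH (10 mol%), CH2Cl2, −20 → 0 °C
Reagents that add atoms: N-bromosuccinimide O=C1CCC(=O)N1Br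
Why: Amine-catalysed ortho-selective electrophilic bromination of a phenol, in which the N-bromoamine is hydrogen-bonded to the OH and delivers bromine ortho; of the two ortho carbons, the one para to OMe is far more reactive than the one between the two oxygens.

Step 2
Reactants: 2 2-bromo-5-methoxy-3-methylphenol
Product: 3 2-bromo-4-chloro-5-methoxy-3-methylphenol
Conditions: SO2Cl2 (1.05 equiv), CH2Cl2, 0 °C → rt, dark
Reagents that add atoms: sulfuryl chloride O=S(=O)(Cl)Cl
Why: Electrophilic aromatic chlorination para to the free OH; the only other open carbon lies between OH and OMe, the least reactive site of a resorcinol monoether.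

Step 3
Reactants: 3 2-bromo-4-chloro-5-methoxy-3-methylphenol
Product: 4 2-bromo-4-chloro-5-methoxy-1-(methoxymethoxy)-3-methylbenzene
Conditions: MOMCl (1.5 equiv), iPr2NEt (2 equiv), CH2Cl2, 0 °C → rt
Reagents that add atoms: chloromethyl methyl ether COCCl
Why: O-alkylation (MOM protection) masks the acidic OH and leaves one ring hydrogen, flanked by OMOM and OMe, as the metalation site for step 7.

Step 4
Reactants: 5 5-chloro-2,4-dihydroxybenzaldehyde
Product: 6 5-chloro-2,4-bis(methoxymethoxy)benzaldehyde
Conditions: MOMCl (3 equiv), iPr2NEt (4 equiv), CH2Cl2, 0 °C → reflux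
Reagents that add atoms: chloromethyl methyl ether COCCl
Why: Double O-alkylation (MOM protection); the hydrogen-bonded 2-OH needs the excess reagent and warming.

Step 5
Reactants: 6 5-chloro-2,4-bis(methoxymethoxy)benzaldehyde
Product: 7 1-chloro-5-(dimethoxymethyl)-2,4-bis(methoxymethoxy)benzene
Conditions: HC(OMe)3 (3 equiv), MeOH, PPTS (2 mol%), rt; Et3N quench
Reagents that add atoms: trimethyl orthoformate COC(OC)OC
Why: Acid-catalysed acetalisation driven by the orthoformate hides the aldehyde from LiTMP and organolithiums; PPTS at rt is mild enough to leave the aryl MOM ethers intact.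

Step 6
Reactants: 7 1-chloro-5-(dimethoxymethyl)-2,4-bis(methoxymethoxy)benzene
Product: 9 [3-chloro-5-(dimethoxymethyl)-2,6-bis(methoxymethoxy)phenyl]trimethylsilane, via aryllithium 8 (not isolated)
Conditions: n-BuLi (1.1 equiv), THF, −78 → −45 °C, 1 h; TMSCl (1.3 equiv), −78 °C → rt
Reagents that add atoms: chlorotrimethylsilane C[Si](C)(C)Cl
Why: Cooperative directed ortho-metalation between the two OMOM groups, then C-silylation; SiMe3 blocks the most acidic ring hydrogen (future C4'–H) so that in step 7 LiTMP can only remove the hydrogen ortho to chlorine, and it is acid-labile at the end.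

Step 7
Reactants: 4 2-bromo-4-chloro-5-methoxy-1-(methoxymethoxy)-3-methylbenzene; 10 2-isocyano-2,4,4-trimethylpentane; 9 [3-chloro-5-(dimethoxymethyl)-2,6-bis(methoxymethoxy)phenyl]trimethylsilane; 11 1-bromo-3-methylbut-2-ene
Product: 17 1-[3-bromo-5-chloro-6-methoxy-2-(methoxymethoxy)-4-methylphenyl]-1-[2-(dimethoxymethyl)-3,5-bis(methoxymethoxy)-6-(3-methylbut-2-enyl)-4-(trimethylsilyl)phenyl]-N-(2,4,4-trimethylpentan-2-yl)methanimine, via ring A aryllithium 12 (not isolated), via lithium aldimine 13 (not isolated), via ortho-lithiated chloroarene 14 (not isolated), via ring B aryne 15 (not isolated), via ortho-lithiated ketimine 16 (not isolated)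
Conditions: one pot: 4, LiTMP (1.05 equiv), THF, −78 °C; 10 (1.0 equiv), −78 → 0 °C; 9 (1.3 equiv), −45 °C, LiTMP (1.4 equiv, added over 1 h), −45 → −15 °C; 11 (3 equiv), −78 → 0 °C
Reagents that add atoms: 2-isocyano-2,4,4-trimethylpentane 10 CC(C)(C)CC(C)(C)[N+]#[C-]; 1-bromo-3-methylbut-2-ene 11 CC(C)=CCBr
Why: Proposed new method: LiTMP (no Br–Li exchange) removes the only ring hydrogen of 4 to give 12, which adds to the isocyanide carbon to give lithium aldimine 13, a masked aroyl anion whose planar sp2 carbon avoids a quaternary sp3 centre between two di-ortho-substituted rings; LiTMP then removes the only ring hydrogen of 9 (ortho to Cl) and loss of LiCl from 14 gives aryne 15; 13 attacks the aryne carbon distal to the flanking OMOM (C1', the usual 3-alkoxyaryne regiochemistry), which forms the key carbonyl C–C1' bond and the OMOM-chelated aryllithium 16, and 16 is alkylated by prenyl bromide (SN2) faster than the hindered amine TMPH can protonate it; the closest known reaction types are the Walborsky lithium aldimine ketone synthesis and LiTMP-mediated aryne carbolithiation with electrophilic trapping of the resulting aryllithium.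

Step 8
Reactants: 17 the N-tert-octyl ketimine from step 7
Product: 18 Pestalone G, 2-(3-bromo-5-chloro-2-hydroxy-6-methoxy-4-methylbenzoyl)-4,6-dihydroxy-3-(3-methylbut-2-enyl)benzaldehyde
Conditions: 3 M HCl (aq), MeOH–THF, 40 °C, dark; acidic extractive work-up (the amine stays in water as its hydrochloride)
Reagents that add atoms: water O
Why: Global acid hydrolysis: the acetal opens first, the hindered ketimine is hydrolysed with help from the neighbouring aldehyde hydrate (oxygen delivery through a five-membered ring), the MOM acetals are cleaved with MeOH trapping formaldehyde as dimethoxymethane, and the aryl–Si bond flanked by two hydroxyls undergoes ipso-protodesilylation; no stereocentre is formed.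

## Compound list

1 | 3-methoxy-5-methylphenol | COc1cc(C)cc(O)c1 | starting material
2 | 2-bromo-5-methoxy-3-methylphenol | COc1cc(O)c(Br)c(C)c1 | intermediate
3 | 2-bromo-4-chloro-5-methoxy-3-methylphenol | COc1cc(O)c(Br)c(C)c1Cl | intermediate
4 | 2-bromo-4-chloro-5-methoxy-1-(methoxymethoxy)-3-methylbenzene | COCOc1cc(OC)c(Cl)c(C)c1Br | intermediate
5 | 5-chloro-2,4-dihydroxybenzaldehyde | O=Cc1cc(Cl)c(O)cc1O | starting material
6 | 5-chloro-2,4-bis(methoxymethoxy)benzaldehyde | O=Cc1cc(Cl)c(OCOC)cc1OCOC | intermediate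
7 | 1-chloro-5-(dimethoxymethyl)-2,4-bis(methoxymethoxy)benzene | COC(OC)c1cc(Cl)c(OCOC)cc1OCOC | intermediate
8 | [3-chloro-5-(dimethoxymethyl)-2,6-bis(methoxymethoxy)phenyl]lithium | COC(OC)c1cc(Cl)c(OCOC)c([Li])c1OCOC | intermediate (not isolated)
9 | [3-chloro-5-(dimethoxymethyl)-2,6-bis(methoxymethoxy)phenyl]trimethylsilane | COC(OC)c1cc(Cl)c(OCOC)c([Si](C)(C)C)c1OCOC | intermediate
10 | 2-isocyano-2,4,4-trimethylpentane (1,1,3,3-tetramethylbutyl isocyanide) | CC(C)(C)CC(C)(C)[N+]#[C-] | starting material
11 | 1-bromo-3-methylbut-2-ene (prenyl bromide) | CC(C)=CCBr | starting material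
12 | [3-bromo-5-chloro-6-methoxy-2-(methoxymethoxy)-4-methylphenyl]lithium | [Li]c1c(OC)c(Cl)c(C)c(Br)c1OCOC | intermediate (not isolated)
13 | lithium aldimine, C-lithio-1-[3-bromo-5-chloro-6-methoxy-2-(methoxymethoxy)-4-methylphenyl]-N-(2,4,4-trimethylpentan-2-yl)methanimine | [Li]C(=NC(C)(C)CC(C)(C)C)c1c(OC)c(Cl)c(C)c(Br)c1OCOC | intermediate (not isolated)
14 | [2-chloro-6-(dimethoxymethyl)-3,5-bis(methoxymethoxy)-4-(trimethylsilyl)phenyl]lithium | COC(OC)c1c([Li])c(Cl)c(OCOC)c([Si](C)(C)C)c1OCOC | intermediate (not isolated)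
15 | 3-(dimethoxymethyl)-4,6-bis(methoxymethoxy)-5-(trimethylsilyl)-1,2-didehydrobenzene (ring B aryne) | COC(OC)C1=C(OCOC)C([Si](C)(C)C)=C(OCOC)C#C1 | intermediate (not isolated)
16 | ortho-lithiated ketimine (17 with Li at C6' in place of the prenyl group) | COC(OC)c1c(OCOC)c([Si](C)(C)C)c(OCOC)c([Li])c1C(=NC(C)(C)CC(C)(C)C)c1c(OC)c(Cl)c(C)c(Br)c1OCOC | intermediate (not isolated)
17 | 1-[3-bromo-5-chloro-6-methoxy-2-(methoxymethoxy)-4-methylphenyl]-1-[2-(dimethoxymethyl)-3,5-bis(methoxymethoxy)-6-(3-methylbut-2-enyl)-4-(trimethylsilyl)phenyl]-N-(2,4,4-trimethylpentan-2-yl)methanimine (imine geometry not defined) | COC(OC)c1c(OCOC)c([Si](C)(C)C)c(OCOC)c(CC=C(C)C)c1C(=NC(C)(C)CC(C)(C)C)c1c(OC)c(Cl)c(C)c(Br)c1OCOC | intermediate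
18 | Pestalone G, 2-(3-bromo-5-chloro-2-hydroxy-6-methoxy-4-methylbenzoyl)-4,6-dihydroxy-3-(3-methylbut-2-enyl)benzaldehyde (achiral) | COc1c(Cl)c(C)c(Br)c(O)c1C(=O)c1c(C=O)c(O)cc(O)c1CC=C(C)C | target

## Step count and risks

Total step count: 8. Longest linear sequence: 5 steps (1 → 2 → 3 → 4 → 17 → 18; the ring B branch 5 → 6 → 7 → 9 → 17 → 18 is equally long).

**Step 7 (most likely to fail).** The isocyanide insertion into hindered aryllithium 12 may be slow, or lithium aldimine 13 may lose the race for aryne 15 to LiTMP or to 14. The fallback replaces the in-situ lithium aldimine by a pre-formed, isolable dithiane anion as the masked aroyl anion, at the cost of an sp3 centre between two di-ortho-substituted rings. It sets out from 4 and comes back at 18. Compound 4 is lithiated with LiTMP as before and 12 is quenched with 2-chloro-1,3-dithiane (from 1,3-dithiane and NCS) to give 2-[3-bromo-5-chloro-6-methoxy-2-(methoxymethoxy)-4-methylphenyl]-1,3-dithiane F1. F1 is deprotonated at the dithiane carbon with LiTMP and combined with aryne 15 (from 9 and LiTMP, −45 → −15 °C) and then prenyl bromide 11 to give the 2,2-diaryl-1,3-dithiane F2. MeI/CaCO3 in aqueous MeCN unmasks the ketone to give the protected benzophenone F3. The acid treatment of step 8 then converts F3 into 18.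

**Step 8.** The hindered ketimine may hydrolyse slowly, and forcing acid could cyclise the prenyl group onto O5' (chroman) or leave the C4'–Si bond intact. The fallback splits the single acidolysis into three separate unveilings by different reagent classes. It sets out from 17 and comes back at 18. Aqueous oxalic acid in THF at rt hydrolyses only the ketimine and the acetal and gives the MOM- and silyl-protected keto-aldehyde F4. NaHSO4·SiO2 in CH2Cl2 at rt, a heterogeneous acid that tolerates ortho-prenyl phenols, removes the three MOM groups to give 5-(trimethylsilyl)-Pestalone G F5. Buffered fluoride (TBAF/AcOH, THF, 0 °C) then cleaves the C–Si bond through the keto tautomer of the flanked resorcinol and gives 18.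

**Step 1.** Ortho-bromination may give some of the para-to-OH isomer or dibromide. The fallback reverses the order of the two halogenations and uses a different selectivity element. It sets out from 1 and comes back at 3. Para-selective chlorination of 1 (SO2Cl2 with catalytic Ph2S/AlCl3, a bulky para-directing chlorinating system) gives 4-chloro-3-methoxy-5-methylphenol F6. NBS then brominates the only remaining unhindered activated carbon (ortho to OH, para to OMe) and gives 3.

Further compounds
F1 | step 7 | 2-[3-bromo-5-chloro-6-methoxy-2-(methoxymethoxy)-4-methylphenyl]-1,3-dithiane | COCOc1c(Br)c(C)c(Cl)c(OC)c1C1SCCCS1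
F2 | step 7 | 2-[3-bromo-5-chloro-6-methoxy-2-(methoxymethoxy)-4-methylphenyl]-2-[2-(dimethoxymethyl)-3,5-bis(methoxymethoxy)-6-(3-methylbut-2-enyl)-4-(trimethylsilyl)phenyl]-1,3-dithiane | COC(OC)c1c(OCOC)c([Si](C)(C)C)c(OCOC)c(CC=C(C)C)c1C1(SCCCS1)c1c(OC)c(Cl)c(C)c(Br)c1OCOC
F3 | step 7 | [3-bromo-5-chloro-6-methoxy-2-(methoxymethoxy)-4-methylphenyl][2-(dimethoxymethyl)-3,5-bis(methoxymethoxy)-6-(3-methylbut-2-enyl)-4-(trimethylsilyl)phenyl]methanone | COC(OC)c1c(OCOC)c([Si](C)(C)C)c(OCOC)c(CC=C(C)C)c1C(=O)c1c(OC)c(Cl)c(C)c(Br)c1OCOC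
F4 | step 8 | 2-[3-bromo-5-chloro-6-methoxy-2-(methoxymethoxy)-4-methylbenzoyl]-4,6-bis(methoxymethoxy)-3-(3-methylbut-2-enyl)-5-(trimethylsilyl)benzaldehyde | O=Cc1c(OCOC)c([Si](C)(C)C)c(OCOC)c(CC=C(C)C)c1C(=O)c1c(OC)c(Cl)c(C)c(Br)c1OCOC
F5 | step 8 | 2-(3-bromo-5-chloro-2-hydroxy-6-methoxy-4-methylbenzoyl)-4,6-dihydroxy-3-(3-methylbut-2-enyl)-5-(trimethylsilyl)benzaldehyde | COc1c(Cl)c(C)c(Br)c(O)c1C(=O)c1c(C=O)c(O)c([Si](C)(C)C)c(O)c1CC=C(C)C
F6 | step 1 | 4-chloro-3-methoxy-5-methylphenol | COc1cc(O)cc(C)c1Cl
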